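The rate constants are invented, and the outcome is calculated.

The pitfall in this flask is to read 1.20 equiv of nucleophile as an excess: one electrophile can cost two nucleophiles, the first on its way to target, the second when that target goes on to over-reaction product B.

electrophile 0.25 M; nucleophile 1.20 equiv; free base 2.00 equiv; time 10 min

    electrophile + nucleophile → acid set free + target (k1 = 0.081 /M/s)
    nucleophile + acid set free ⇌ protonated nucleophile, settled at all times (K2 = 43 /M)
    acid set free + free base ⇌ salt of the base (K3 = 110 /M, k3 = 0.81 /M/s)
    target → over-reaction product A (k4 = 3.0 × 10⁻⁵ /s)
    nucleophile + target → over-reaction product B (k5 = 0.031 /M/s)

- part of the electrophile that has reacted at 10 min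
- share of the unused nucleophile that is free and not bound as protonated nucleophile, at 10 min

Steps 1 and 5 take the same free nucleophile, so the share bound by acid drops out of their ratio, and time drops out with it. I freeze s = 0.383, the spoil ratio, the rate constant of step 5 over that of step 1, a selectivity factor. I drop step 4, whose half-life of 6.4 h is longer than 10 min. With x the electrophile left and T the target, both per electrophile charged, the curve is

T = (x^s − x)/(1 − s)

It starts with one target gained per electrophile lost, and it peaks at x = s^(1/(1 − s)) = 21.1%, where target stands at 55.1%. It stops where the nucleophile used, 2(1 − x) − T, equals the charge, which makes nucleophile the limiting reagent. Solving for x and starting from a trial T of 0.5, I go round between budget and curve: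

x: 15.0%, 13.0%, 13.4%; target 53.4%

Near that level, steps 1 and 5 together use free nucleophile with a half-life of about 1.68 min, the part bound by acid left aside, which is shorter than 10 min, so I commit to 86.6% reacted. The free base has the larger binding constant, 110 /M against 43 /M for the nucleophile, so I count all the acid set free as salt of the base, and that balance gives acid at 0.00694 M and a free share of 77.0%.

The forecast says 86% and 78%, holding that “this side reaction starves the electrophile of nucleophile”.

The simulation gives 86.0% and 78.1%. In this flask, at 0.599 min, step 1 uses nucleophile 3.9 times as fast as step 5. At 10 min, electrophile at 14.0% and target at 52.8% of the electrophile charged, divided by the spoil ratio, put that ratio at 0.692, with nucleophile down to 1.14% of its own charge. The neighbour flask with 0.500 equiv of free base has a free share of 24.1%; at its 18.0% of electrophile the curve reads 54.9% target, and that flask holds 54.1%.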